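**Plan** (labdane numbering)

1. Retrosynthesis: the malonate half ester and the C-15 oxidation level are adjusted last; with a helper ketone at C-6, ring B is cut at C-7–C-8 and ring A at the ring-fusion bond C-5–C-10, which opens the decalin to an acyclic keto-enyne.
2. Enabling feature: C-6 is the only ring B methylene flanked by both cut termini (C-5, C-7), so a C-6 ketone makes both carbons enol nucleophiles; the C-10 methyl and the C-8 exocyclic methylene are the Markovnikov hydro-alkylation retrons of a C-1=C-10 alkene and a C-8≡C-17 terminal alkyne.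
3. Forward: in one operation the ketone adds through C-5 to C-10 (ring A first) and then through C-7 to C-8 (ring B); ring size enforces this order.
4. The chain comes from methyl geranate (C-9, C-11 to C-16, C-10, C-20), mesityl oxide plus a butenyl Grignard reagent (C-1 to C-7, C-18, C-19) and a silylacetylene (C-8, C-17), joined by SN2' alkynylation and cross-metathesis.
5. Stereochemistry: C-9 by a catalyst-controlled copper SN2' alkynylation; C-10 relayed from C-9 in the chair of the first closure; C-5 from that chair and by equilibration next to the C-6 ketone; the 13E alkene is carried over from geranate.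
6. The C-6 ketone is then deleted through its tosylhydrazone, the ester reduced and the alcohol opened onto Meldrum's acid.

Key step: step 7

Assumption: methyl geranate is used as the pure (2E) isomer, and the 7E/7Z mixture formed in step 5 is not separated because both isomers give the same C-10 cation in step 7.

**Step 1**
Reactants: 1 4-methylpent-3-en-2-one (mesityl oxide); 2 but-3-en-1-ylmagnesium bromide
Product: 3 4,4-dimethyloct-7-en-2-one
Conditions: CuBr·SMe2 (5 mol%), THF, −40 to 0 °C; then 1 M HCl
Reagents that add atoms: none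
Why: Copper-catalysed conjugate addition of a Grignard reagent to the β,β-disubstituted enone builds the C-4 gem-dimethyl quaternary carbon; no stereocentre is formed.

**Step 2**
Reactants: 4 methyl (2E)-3,7-dimethylocta-2,6-dienoate (methyl geranate)
Product: 5 methyl (2E,6E)-8-hydroxy-3,7-dimethylocta-2,6-dienoate
Conditions: SeO2 (0.1 equiv), salicylic acid (0.1 equiv), t-BuOOH (3 equiv), CH2Cl2, 20 °C
Reagents that add atoms: tert-butyl hydroperoxide, CC(C)(C)OO (terminal oxidant; the oxygen is passed on through selenium dioxide, O=[Se]=O)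
Why: Riley allylic oxidation (ene reaction then [2,3]-sigmatropic shift) is selective for the (E)-methyl group of the electron-rich 6,7-alkene, the enoate alkene being deactivated; no stereocentre is formed and both alkene geometries are kept.

**Step 3**
Reactants: 5 methyl (2E,6E)-8-hydroxy-3,7-dimethylocta-2,6-dienoate
Product: 6 methyl (2E,6E)-8-[(diethoxyphosphoryl)oxy]-3,7-dimethylocta-2,6-dienoate
Conditions: (EtO)2P(O)Cl, pyridine, DMAP (cat.), CH2Cl2, 0 °C
Reagents that add atoms: diethyl chlorophosphate, CCOP(=O)(Cl)OCC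
Why: O-phosphorylation of the primary allylic alcohol installs the leaving group for allylic substitution; no stereocentre is formed.

**Step 4**
Reactants: 6 methyl (2E,6E)-8-[(diethoxyphosphoryl)oxy]-3,7-dimethylocta-2,6-dienoate; 7 ethynyltri(propan-2-yl)silane
Product: 8 methyl (2E,6S)-3-methyl-6-(prop-1-en-2-yl)-8-[tri(propan-2-yl)silyl]oct-2-en-7-ynoate
Conditions: CuCl (10 mol%), chiral imidazolinium chloride (N-heterocyclic carbene precursor with a 2-hydroxyaryl arm, the enantiomer that leads to the 6S product, 10 mol%), LiOtBu (1.5 equiv), CH2Cl2, 25 °C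
Reagents that add atoms: none
Why: Copper-catalysed enantioselective allylic substitution in the SN2' mode by a copper acetylide attacks the γ-carbon and sets the C-9 stereocentre by catalyst control, while the alkene shifts to give the isopropenyl group.

**Step 5**
Reactants: 8 methyl (2E,6S)-3-methyl-6-(prop-1-en-2-yl)-8-[tri(propan-2-yl)silyl]oct-2-en-7-ynoate; 3 4,4-dimethyloct-7-en-2-one
Product: 9 methyl (2E,6S)-3,7,11,11-tetramethyl-13-oxo-6-{[tri(propan-2-yl)silyl]ethynyl}tetradeca-2,7-dienoate (7E/7Z mixture)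
Conditions: second-generation Hoveyda–Grubbs catalyst [RuCl2(H2IMes)(=CH–C6H4-2-OiPr)] (5 mol%), 3 (4 equiv), CH2Cl2, 40 °C
Reagents that add atoms: none
Why: Olefin cross-metathesis between the 1,1-disubstituted alkene (which does not homodimerise) and an excess of the terminal alkene gives the trisubstituted C-1=C-10 alkene; the silylated alkyne and the conjugated enoate are inert and C-9 is untouched.

**Step 6**
Reactants: 9 methyl (2E,6S)-3,7,11,11-tetramethyl-13-oxo-6-{[tri(propan-2-yl)silyl]ethynyl}tetradeca-2,7-dienoate (7E/7Z mixture)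
Product: 10 methyl (2E,6R)-6-ethynyl-3,7,11,11-tetramethyl-13-oxotetradeca-2,7-dienoate (7E/7Z mixture)
Conditions: Bu4NF, AcOH (1:1), THF, 0 °C
Reagents that add atoms: none
Why: Fluoride-mediated protodesilylation of the alkynylsilane, buffered with acetic acid so that the doubly activated C-9–H is not removed, frees the terminal alkyne (the descriptor changes only through the priority rules).

**Step 7**
Reactants: 10 methyl (2E,6R)-6-ethynyl-3,7,11,11-tetramethyl-13-oxotetradeca-2,7-dienoate (7E/7Z mixture)
Product: 12 methyl (2E)-3-methyl-5-[(1R,4aR,8aS)-5,5,8a-trimethyl-2-methylidene-4-oxodecahydronaphthalen-1-yl]pent-2-enoate, via monocyclic ring A ketone 11 (not isolated)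
Conditions: [Au(IPr)]NTf2 (5 mol%; IPr = 1,3-bis(2,6-diisopropylphenyl)imidazol-2-ylidene), HNTf2 (2 mol%), dry toluene, 60 °C
Reagents that add atoms: none
Why: Proposed new method: acid- and gold-promoted enolisation of the C-6 ketone lets the Markovnikov-activated C-1=C-10 alkene (protonated or gold-bound, cationic character at tertiary C-10) be captured by enol carbon C-5 to give 11, whose methyl-ketone enol then adds through C-7 to the internal carbon C-8 of the gold-bound terminal alkyne, and protodeauration leaves the exocyclic methylene. The closest known reaction types are the gold-catalysed intramolecular hydroalkylation of unactivated alkenes by simple ketones and the Conia-ene-type gold-catalysed exo-dig cyclisation of ketone enols or silyl enol ethers onto alkynes; new is their coupling at the two α-carbons of one ketone. Ring A closes 6-(enolexo)-endo-trig at the alkene and ring B closes 6-(enolendo)-exo-dig at the alkyne. C-10 is set by the C-9 stereocentre: in the chair transition state the C-20 methyl is axial, the C-9 substituent equatorial with its hydrogen turned inward, the homoallylic chain anti to the incoming C-5 and the slim ethynyl group gauche to it; C-5 follows from the equatorial acyl group in the same chair and, being α to the C-6 ketone, settles to the trans-fused isomer by enolisation. The step needs regioselectivity between the two α-carbons and the two π bonds, which ring size secures (only C-5 reaches C-10 through a six-membered ring, and C-7 reaches C-8 only after ring A exists), and chemoselectivity against the enoate alkene, which is electron-poor and not activated.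

**Step 8**
Reactants: 12 methyl (2E)-3-methyl-5-[(1R,4aR,8aS)-5,5,8a-trimethyl-2-methylidene-4-oxodecahydronaphthalen-1-yl]pent-2-enoate
Product: 13 methyl (2E)-3-methyl-5-[(1R,4aR,8aS)-5,5,8a-trimethyl-2-methylidene-4-{2-[(4-methylphenyl)sulfonyl]hydrazinylidene}decahydronaphthalen-1-yl]pent-2-enoate
Conditions: TsNHNH2, MeOH, 4 Å molecular sieves, 60 °C
Reagents that add atoms: 4-methylbenzenesulfonohydrazide, Cc1ccc(cc1)S(=O)(=O)NN
Why: Hydrazone formation under neutral conditions keeps the β,γ-alkene in place and leaves C-5 in the more stable trans-fused form; the β,β-disubstituted enoate does not take up the hydrazide.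

**Step 9**
Reactants: 13 methyl (2E)-3-methyl-5-[(1R,4aR,8aS)-5,5,8a-trimethyl-2-methylidene-4-{2-[(4-methylphenyl)sulfonyl]hydrazinylidene}decahydronaphthalen-1-yl]pent-2-enoate
Product: 15 methyl (2E)-3-methyl-5-[(1R,4aR,8aR)-5,5,8a-trimethyl-2-methylidenedecahydronaphthalen-1-yl]pent-2-enoate (methyl ent-copalate), via N-boryl hydrazide 14 (not isolated)
Conditions: catecholborane (2 equiv), CHCl3, 0 °C; then NaOAc·3H2O, 60 °C
Reagents that add atoms: none
Why: Tosylhydrazone reduction with catecholborane followed by acetate-induced loss of sulfinate and dinitrogen (a mild Wolff–Kishner-type deoxygenation through a diazene) turns C-6 into a methylene group without strong base, so the 8(17)-alkene, the enoate and the ring stereocentres are untouched.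

**Step 10**
Reactants: 15 methyl (2E)-3-methyl-5-[(1R,4aR,8aR)-5,5,8a-trimethyl-2-methylidenedecahydronaphthalen-1-yl]pent-2-enoate
Product: 16 (2E)-3-methyl-5-[(1R,4aR,8aR)-5,5,8a-trimethyl-2-methylidenedecahydronaphthalen-1-yl]pent-2-en-1-ol (ent-copalol)
Conditions: i-Bu2AlH (2.5 equiv), CH2Cl2, −78 °C; aq. potassium sodium tartrate
Reagents that add atoms: none
Why: 1,2-Reduction of the α,β-unsaturated ester with diisobutylaluminium hydride gives the allylic alcohol with retention of the E geometry.

**Step 11**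
Reactants: 16 (2E)-3-methyl-5-[(1R,4aR,8aR)-5,5,8a-trimethyl-2-methylidenedecahydronaphthalen-1-yl]pent-2-en-1-ol; 17 2,2-dimethyl-1,3-dioxane-4,6-dione (Meldrum's acid)
Product: 18 3-{[(2E)-3-methyl-5-[(1R,4aR,8aR)-5,5,8a-trimethyl-2-methylidenedecahydronaphthalen-1-yl]pent-2-en-1-yl]oxy}-3-oxopropanoic acid (target)
Conditions: toluene, 90 °C
Reagents that add atoms: none
Why: Thermal ring opening of Meldrum's acid by the alcohol (acyl transfer with loss of acetone) gives the malonic half ester directly, without a protecting group and without touching the stereocentres.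

**Compound list**

1 | 4-methylpent-3-en-2-one (mesityl oxide) | CC(=O)C=C(C)C | starting material
2 | but-3-en-1-ylmagnesium bromide | C=CCC[Mg]Br | starting material
3 | 4,4-dimethyloct-7-en-2-one | CC(=O)CC(C)(C)CCC=C | intermediate
4 | methyl (2E)-3,7-dimethylocta-2,6-dienoate (methyl geranate) | CC(C)=CCC/C(C)=C/C(=O)OC | starting material
5 | methyl (2E,6E)-8-hydroxy-3,7-dimethylocta-2,6-dienoate | OC/C(C)=C/CC/C(C)=C/C(=O)OC | intermediate
6 | methyl (2E,6E)-8-[(diethoxyphosphoryl)oxy]-3,7-dimethylocta-2,6-dienoate | CCOP(=O)(OCC)OC/C(C)=C/CC/C(C)=C/C(=O)OC | intermediate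
7 | ethynyltri(propan-2-yl)silane | C#C[Si](C(C)C)(C(C)C)C(C)C | starting material
8 | methyl (2E,6S)-3-methyl-6-(prop-1-en-2-yl)-8-[tri(propan-2-yl)silyl]oct-2-en-7-ynoate | CC(=C)[C@@H](C#C[Si](C(C)C)(C(C)C)C(C)C)CC/C(C)=C/C(=O)OC | intermediate
9 | methyl (2E,6S)-3,7,11,11-tetramethyl-13-oxo-6-{[tri(propan-2-yl)silyl]ethynyl}tetradeca-2,7-dienoate (7E/7Z mixture) | CC(=O)CC(C)(C)CCC=C(C)[C@@H](C#C[Si](C(C)C)(C(C)C)C(C)C)CC/C(C)=C/C(=O)OC | intermediate
10 | methyl (2E,6R)-6-ethynyl-3,7,11,11-tetramethyl-13-oxotetradeca-2,7-dienoate (7E/7Z mixture) | CC(=O)CC(C)(C)CCC=C(C)[C@@H](C#C)CC/C(C)=C/C(=O)OC | intermediate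
11 | methyl (2E,6R)-6-[(1S,2R)-2-acetyl-1,3,3-trimethylcyclohexyl]-3-methyloct-2-en-7-ynoate | CC(=O)[C@@H]1C(C)(C)CCC[C@@]1(C)[C@@H](C#C)CC/C(C)=C/C(=O)OC | intermediate
12 | methyl (2E)-3-methyl-5-[(1R,4aR,8aS)-5,5,8a-trimethyl-2-methylidene-4-oxodecahydronaphthalen-1-yl]pent-2-enoate | C=C1CC(=O)[C@@H]2C(C)(C)CCC[C@@]2(C)[C@@H]1CC/C(C)=C/C(=O)OC | intermediate
13 | methyl (2E)-3-methyl-5-[(1R,4aR,8aS)-5,5,8a-trimethyl-2-methylidene-4-{2-[(4-methylphenyl)sulfonyl]hydrazinylidene}decahydronaphthalen-1-yl]pent-2-enoate | C=C1CC(=NNS(=O)(=O)c2ccc(C)cc2)[C@@H]2C(C)(C)CCC[C@@]2(C)[C@@H]1CC/C(C)=C/C(=O)OC | intermediate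
14 | methyl (2E)-5-[(1R,4aR,8aS)-4-{1-(1,3,2-benzodioxaborol-2-yl)-2-[(4-methylphenyl)sulfonyl]hydrazinyl}-5,5,8a-trimethyl-2-methylidenedecahydronaphthalen-1-yl]-3-methylpent-2-enoate (configuration at C-4 of the ring not defined) | C=C1CC(N(B2Oc3ccccc3O2)NS(=O)(=O)c2ccc(C)cc2)[C@@H]2C(C)(C)CCC[C@@]2(C)[C@@H]1CC/C(C)=C/C(=O)OC | intermediate
15 | methyl (2E)-3-methyl-5-[(1R,4aR,8aR)-5,5,8a-trimethyl-2-methylidenedecahydronaphthalen-1-yl]pent-2-enoate (methyl ent-copalate) | C=C1CC[C@@H]2C(C)(C)CCC[C@@]2(C)[C@@H]1CC/C(C)=C/C(=O)OC | intermediate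
16 | (2E)-3-methyl-5-[(1R,4aR,8aR)-5,5,8a-trimethyl-2-methylidenedecahydronaphthalen-1-yl]pent-2-en-1-ol (ent-copalol) | C=C1CC[C@@H]2C(C)(C)CCC[C@@]2(C)[C@@H]1CC/C(C)=C/CO | intermediate
17 | 2,2-dimethyl-1,3-dioxane-4,6-dione (Meldrum's acid) | CC1(C)OC(=O)CC(=O)O1 | starting material
18 | 3-{[(2E)-3-methyl-5-[(1R,4aR,8aR)-5,5,8a-trimethyl-2-methylidenedecahydronaphthalen-1-yl]pent-2-en-1-yl]oxy}-3-oxopropanoic acid | C=C1CC[C@@H]2C(C)(C)CCC[C@@]2(C)[C@@H]1CC/C(C)=C/COC(=O)CC(=O)O | target

**Step count**

Total: 11 steps. Longest linear sequence: 10 steps (4 to 18, steps 2 to 11).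

**Steps most likely to fail**

Step 7 (the proposed new method). The tertiary C-10 cation may lose a proton toward C-9, which would erode the C-9 configuration, or may be captured with poor facial selectivity. The carbonyl oxygen may compete with C-7 for the activated alkyne, and the new exocyclic alkene may migrate into conjugation with the C-6 ketone under the acidic gold conditions. The fallback sets out from 10, comes back at 12, and separates the two closures using known reactions. Markovnikov hydrochlorination of the trisubstituted alkene of 10 (dry HCl, CH2Cl2, −30 °C) would give the tertiary chloride methyl (2E,6R)-7-chloro-6-ethynyl-3,7,11,11-tetramethyl-13-oxotetradec-2-enoate F1. Silylation of its ketone under equilibrating conditions (Me3SiOTf, Et3N, CH2Cl2, 20 °C) would give the more substituted trimethylsilyl enol ether methyl (2E,6R)-7-chloro-6-ethynyl-3,7,11,11-tetramethyl-13-[(trimethylsilyl)oxy]tetradeca-2,12-dienoate F2; the terminal regioisomer cannot cyclise and is recycled after hydrolysis. TiCl4 in CH2Cl2 at −78 °C then closes ring A by tert-alkylation of the silyl enol ether to give 11, now isolated. Silylation of 11 on the methyl side (Me3SiOTf, Et3N, CH2Cl2, 0 °C) gives methyl (2E,6R)-3-methyl-6-{(1S,2R)-1,3,3-trimethyl-2-[1-(trimethylsilyloxy)ethenyl]cyclohexyl}oct-2-en-7-ynoate F3, which should close ring B 6-exo-dig with [Au(PPh3)]NTf2 in CH2Cl2/MeOH at 20 °C to give 12.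

Step 5. Metathesis at the hindered, α-branched 1,1-disubstituted alkene may be slow, while self-metathesis of the partner uses up the catalyst. The fallback sets out from 8 (with 1 as the second building block), comes back at 12 through step 7, and replaces metathesis by an allyl–alkyl coupling. Ene-type allylic chlorination of the isopropenyl group of 8 (NaOCl, CeCl3·7H2O, CH2Cl2/H2O, 0 °C) would give methyl (2E,6R)-7-(chloromethyl)-3-methyl-6-{[tri(propan-2-yl)silyl]ethynyl}octa-2,7-dienoate F7. Copper-catalysed addition of vinylmagnesium bromide to 1, as in step 1, gives 4,4-dimethylhex-5-en-2-one F8, and hydroboration of its vinyl group with 9-BBN-H (THF, 0 °C) gives 9-(3,3-dimethyl-5-oxohexyl)-9-borabicyclo[3.3.1]nonane F9. Copper-catalysed coupling of F9 with F7 (CuOAc, KOMe, THF, 40 °C) gives methyl (2E,6S)-3,11,11-trimethyl-7-methylidene-13-oxo-6-{[tri(propan-2-yl)silyl]ethynyl}tetradec-2-enoate F10. Desilylation as in step 6 gives methyl (2E,6S)-6-ethynyl-3,11,11-trimethyl-7-methylidene-13-oxotetradec-2-enoate F11, the double-bond isomer of 10, which under the conditions of step 7 gives the same C-10 cation and hence 11 and 12.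

Step 4. On this β-methyl-substituted allylic phosphate the catalyst may discriminate the enantiotopic faces poorly, or direct α-substitution may compete with the SN2' path. The fallback sets out from 5, comes back at 8, and sets C-9 by reagent-controlled epoxidation instead. Sharpless asymmetric epoxidation of 5 (Ti(OiPr)4, D-(−)-diethyl tartrate, t-BuOOH, 4 Å molecular sieves, CH2Cl2, −20 °C) would give methyl (2E)-5-[(2R,3R)-3-(hydroxymethyl)-3-methyloxiran-2-yl]-3-methylpent-2-enoate F4. Opening of the epoxide at the secondary carbon with inversion by the alkynylalane Et2Al–C≡C–Si(iPr)3 (made from 7 with n-BuLi and Et2AlCl; toluene, 0 °C) gives methyl (2E,6R,7S)-7,8-dihydroxy-3,7-dimethyl-6-{[tri(propan-2-yl)silyl]ethynyl}oct-2-enoate F5. 1,1'-Thiocarbonyldiimidazole (toluene, 80 °C) converts the diol into methyl (2E,6R)-3-methyl-6-[(4S)-4-methyl-2-sulfanylidene-1,3-dioxolan-4-yl]-8-[tri(propan-2-yl)silyl]oct-2-en-7-ynoate F6, and Corey–Winter olefination with P(OMe)3 at 110 °C gives 8.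

**Further compounds**

F1 | step 7 | methyl (2E,6R)-7-chloro-6-ethynyl-3,7,11,11-tetramethyl-13-oxotetradec-2-enoate (C-7 epimers) | CC(=O)CC(C)(C)CCCC(C)(Cl)[C@@H](C#C)CC/C(C)=C/C(=O)OC
F2 | step 7 | methyl (2E,6R)-7-chloro-6-ethynyl-3,7,11,11-tetramethyl-13-[(trimethylsilyl)oxy]tetradeca-2,12-dienoate | CC(O[Si](C)(C)C)=CC(C)(C)CCCC(C)(Cl)[C@@H](C#C)CC/C(C)=C/C(=O)OC
F3 | step 7 | methyl (2E,6R)-3-methyl-6-{(1S,2R)-1,3,3-trimethyl-2-[1-(trimethylsilyloxy)ethenyl]cyclohexyl}oct-2-en-7-ynoate | C=C(O[Si](C)(C)C)[C@@H]1C(C)(C)CCC[C@@]1(C)[C@@H](C#C)CC/C(C)=C/C(=O)OC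
F4 | step 4 | methyl (2E)-5-[(2R,3R)-3-(hydroxymethyl)-3-methyloxiran-2-yl]-3-methylpent-2-enoate | OC[C@@]1(C)O[C@@H]1CC/C(C)=C/C(=O)OC
F5 | step 4 | methyl (2E,6R,7S)-7,8-dihydroxy-3,7-dimethyl-6-{[tri(propan-2-yl)silyl]ethynyl}oct-2-enoate | OC[C@@](C)(O)[C@@H](C#C[Si](C(C)C)(C(C)C)C(C)C)CC/C(C)=C/C(=O)OC
F6 | step 4 | methyl (2E,6R)-3-methyl-6-[(4S)-4-methyl-2-sulfanylidene-1,3-dioxolan-4-yl]-8-[tri(propan-2-yl)silyl]oct-2-en-7-ynoate | S=C1OC[C@@](C)(O1)[C@@H](C#C[Si](C(C)C)(C(C)C)C(C)C)CC/C(C)=C/C(=O)OC
F7 | step 5 | methyl (2E,6R)-7-(chloromethyl)-3-methyl-6-{[tri(propan-2-yl)silyl]ethynyl}octa-2,7-dienoate | ClCC(=C)[C@@H](C#C[Si](C(C)C)(C(C)C)C(C)C)CC/C(C)=C/C(=O)OC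
F8 | step 5 | 4,4-dimethylhex-5-en-2-one | CC(=O)CC(C)(C)C=C
F9 | step 5 | 9-(3,3-dimethyl-5-oxohexyl)-9-borabicyclo[3.3.1]nonane | CC(=O)CC(C)(C)CCB1C2CCCC1CCC2
F10 | step 5 | methyl (2E,6S)-3,11,11-trimethyl-7-methylidene-13-oxo-6-{[tri(propan-2-yl)silyl]ethynyl}tetradec-2-enoate | CC(=O)CC(C)(C)CCCC(=C)[C@@H](C#C[Si](C(C)C)(C(C)C)C(C)C)CC/C(C)=C/C(=O)OC
F11 | step 5 | methyl (2E,6S)-6-ethynyl-3,11,11-trimethyl-7-methylidene-13-oxotetradec-2-enoate | CC(=O)CC(C)(C)CCCC(=C)[C@@H](C#C)CC/C(C)=C/C(=O)OC
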